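**Assumption:** genipin (bulk gardenia-derived iridoid aglycone, same C5/C9 configuration as the target) is accepted as a cheap commercial chiral-pool starting material. The side-chain acid is used racemic because its carbinol centre ends up sp2.

## Retrosynthetic overview
1. Target ⇐ prismatomerin (phenol acetylation).
2. THF acetal and E-arylidene ⇐ acid-triggered SN2′ addition of the C1 lactol oxygen to C10 of a spiro-butenolide carrying an α-CH(OSi)Ar group.
3. Butenolide (γ-lactone ring) ⇐ intramolecular aldol condensation of a C8 ester enolate onto the C10 aldehyde (key C–C ring closure).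
4. Aldol substrate ⇐ tertiary α-hydroxy aldehyde (from genipin by epoxidation, selenide transposition, oxidation) + β-silyloxy acid chloride (from 4-hydroxybenzaldehyde + methyl acetate).
5. Ring order: dihydropyran and cyclopentene come from genipin → γ-lactone (aldol) → THF acetal (last ring).

Iridoid numbering is used: C1 acetal carbon, O2, C3=C4(CO2Me), C5/C9 ring-fusion CH, C6–C7–C8 cyclopentene carbons, C10 the exocyclic carbon on C8. Lactone carbons are C11 (α), C12 (C=O), C13 (benzylic). β = the face of H-5/H-9.

## Route

### Arm A (core, from genipin)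

**Step 1**
Reactants: 1 genipin
Product: 2 1-O-methylgenipin (1β-OMe)
Conditions: MeOH, PPTS (cat.), rt
Reagents that add atoms: methanol, CO
Why: Acid-catalysed lactol-to-methyl-acetal exchange via the C1 oxocarbenium protects the hemiacetal against NaBH4 and base; the C1 configuration is irrelevant because it is reset in step 14.

**Step 2**
Reactants: 2
Product: 3 7β,8β-epoxide of 2 (C10 CH2OH retained on C8)
Conditions: VO(acac)2 (2 mol %), t-BuOOH, CH2Cl2, 0 °C → rt
Reagents that add atoms: tert-butyl hydroperoxide, CC(C)(C)OO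
Why: Hydroxyl-directed vanadium epoxidation touches only the allylic-alcohol alkene (the ester-conjugated enol ether is inert) and delivers O to the convex β-face (the α-face is blocked by the pyran ring and H-1), which sets the C8–O configuration kept to the target.

**Step 3**
Reactants: 3
Product: 4 trans-hydroxy selenide (7α-SePh, 8β-OH, 8α-CH2OH)
Conditions: PhSeSePh, NaBH4, MeOH–THF, 0 → 50 °C
Reagents that add atoms: diphenyl diselenide, c1ccc(cc1)[Se][Se]c1ccccc1
Why: SN2 anti opening of the epoxide at the less substituted C7 (first half of the Sharpless–Lauer transposition); the borate-complexed selenide is non-basic, which suppresses Payne rearrangement, and MeOH avoids transesterification.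

**Step 4**
Reactants: 4
Product: 5 allylic diol (Δ6,7; 8β-OH; 8α-CH2OH)
Conditions: 30% H2O2, pyridine, CH2Cl2, 0 °C → rt
Reagents that add atoms: none
Why: Selenoxide syn-elimination can only go toward C6 (C8 has no H), giving the Δ6,7 tertiary allylic alcohol without touching the C8 stereocentre.

**Step 5**
Reactants: 5
Product: 6 tertiary α-hydroxy aldehyde (8β-OH, 8α-CHO)
Conditions: SO3·pyridine, DMSO, i-Pr2NEt, CH2Cl2, 0 °C
Reagents that add atoms: none
Why: Parikh–Doering oxidation converts only the primary alcohol (tertiary OH inert) under cold, non-acidic conditions that avoid α-ketol rearrangement.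

### Arm B (side-chain acid chloride)

**Step 6**
Reactants: 7 4-hydroxybenzaldehyde
Product: 8 4-(methoxymethoxy)benzaldehyde
Conditions: MOMCl, i-Pr2NEt, CH2Cl2, 0 °C → rt
Reagents that add atoms: chloromethyl methyl ether, COCCl
Why: Phenol O-alkylation gives a MOM ether that survives enolates and base and is removed by the acid used in step 14.

**Step 7**
Reactants: 8; 9 methyl acetate
Product: 10 methyl (±)-3-hydroxy-3-[4-(methoxymethoxy)phenyl]propanoate
Conditions: LDA, THF, −78 °C (enolise 9), then 8
Reagents that add atoms: none (both partners are numbered reactants)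
Why: Directed aldol addition of the lithium enolate of methyl acetate to a non-enolisable aldehyde; the racemic carbinol is acceptable because C13 becomes sp2.

**Step 8**
Reactants: 10
Product: 11 methyl (±)-3-(TBS-oxy)-3-[4-(methoxymethoxy)phenyl]propanoate
Conditions: TBSCl, imidazole, DMF, rt
Reagents that add atoms: tert-butyldimethylsilyl chloride, CC(C)(C)[Si](C)(C)Cl
Why: Silylation gives a β-silyloxy ester that tolerates enolisation at −78 °C (poor leaving group) but later serves as the acid-ionisable benzylic leaving group.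

**Step 9**
Reactants: 11
Product: 12 (±)-3-(TBS-oxy)-3-[4-(methoxymethoxy)phenyl]propanoic acid
Conditions: LiOH, THF/MeOH/H2O, 0 °C → rt
Reagents that add atoms: lithium hydroxide/water, [Li+].[OH-]
Why: Saponification of the methyl ester; alkyl TBS and aryl MOM ethers are stable to hydroxide.

**Step 10**
Reactants: 12
Product: 13 (±)-acid chloride of 12
Conditions: 1-chloro-N,N,2-trimethylprop-1-en-1-amine (Ghosez reagent), CH2Cl2, 0 °C → rt, used crude
Reagents that add atoms: Ghosez reagent, CC(C)=C(Cl)N(C)C
Why: Neutral acid-chloride formation with no HCl keeps the TBS and MOM ethers intact.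

### Union and endgame

**Step 11**
Reactants: 6; 13
Product: 14 8β-O-acyl α-acyloxy aldehyde (1:1 at C13)
Conditions: 13 (1.5 equiv), DMAP (2 equiv), pyridine, CH2Cl2, 0 °C → rt
Reagents that add atoms: none (both partners are numbered reactants)
Why: DMAP-mediated acyl transfer (acylpyridinium) from an unhindered RCH2COCl esterifies the only hydroxyl, the tertiary C8–OH, with retention at C8.

**Step 12**
Reactants: 14
Product: 15 spiro β-hydroxy-γ-lactone (C8–O–C12(=O)–C11H[CH(OTBS)Ar]–C10H(OH)–C8; diastereomer mixture)
Conditions: LiHMDS (1.1 equiv), THF, 0.01 M, −78 → −40 °C; AcOH quench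
Reagents that add atoms: none
Why: Intramolecular aldol addition of the ester lithium enolate (the only acidic C–H) onto the adjacent non-enolisable aldehyde forms the C10–C11 bond and closes the γ-lactone (classical butenolide-type lactone annulation, formally 5-enolendo-exo-trig); the new C10/C11 centres are erased in steps 13–14.

**Step 13**
Reactants: 15
Product: 16 spiro-butenolide (C10=C11; C11 bears CH(OTBS)Ar; 1:1 at C13)
Conditions: MsCl, Et3N, CH2Cl2, 0 °C; then DBU, 0 °C → rt
Reagents that add atoms: none
Why: Mesylation and E1cB elimination through the acidic C11–H complete the aldol condensation; mesylate leaves far faster than the β′-silyloxy group.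

**Step 14**
Reactants: 16
Product: 17 prismatomerin (free phenol)
Conditions: TFA/H2O (9:1), CH2Cl2, 5 mM, 0 °C → rt; NaHCO3 work-up
Reagents that add atoms: water, O (becomes the C1–O–C10 acetal oxygen)
Why: Acid removes MOM and TBS and hydrolyses the C1 methyl acetal, then the C1 lactol oxygen adds in a vinylogous SN1′/SN2′ sense to C10 of the p-hydroxybenzyl-stabilised allyl cation (5-exo). Only the cis-fused cage can form, so C1 and C10 are dictated by the fixed C8/C9 centres, and the conjugated E-arylidene is the thermodynamic product.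

**Step 15**
Reactants: 17
Product: 18 3-O-acetylprismatomerin (target)
Conditions: Ac2O, pyridine, DMAP (cat.), CH2Cl2, 0 °C
Reagents that add atoms: acetic anhydride, CC(=O)OC(C)=O
Why: Acetylation of the only free hydroxyl (the phenol) under mild base that leaves the acetal, lactone and enoate untouched.

## Compound list
1 | genipin, methyl (1R,4aS,7aS)-1-hydroxy-7-(hydroxymethyl)-1,4a,5,7a-tetrahydrocyclopenta[c]pyran-4-carboxylate | COC(=O)C1=CO[C@@H](O)[C@H]2[C@@H]1CC=C2CO | starting material
2 | 1-O-methylgenipin (1β-OMe) | COC(=O)C1=CO[C@@H](OC)[C@H]2[C@@H]1CC=C2CO | intermediate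
3 | 7β,8β-epoxy-7,8-dihydro-1-O-methylgenipin | COC(=O)C1=CO[C@@H](OC)[C@H]2[C@@H]1C[C@@H]3O[C@]23CO | intermediate
4 | 7α-phenylselanyl-8β-hydroxy-7,8-dihydro-1-O-methylgenipin | COC(=O)C1=CO[C@@H](OC)[C@H]2[C@@H]1C[C@@H]([Se]c3ccccc3)[C@@]2(O)CO | intermediate
5 | Δ6,7-8β-hydroxy-8α-(hydroxymethyl) diol (1-O-methyl) | COC(=O)C1=CO[C@@H](OC)[C@H]2[C@@H]1C=C[C@@]2(O)CO | intermediate
6 | Δ6,7-8β-hydroxy-8α-formyl compound (1-O-methyl) | COC(=O)C1=CO[C@@H](OC)[C@H]2[C@@H]1C=C[C@@]2(O)C=O | intermediate
7 | 4-hydroxybenzaldehyde | O=Cc1ccc(O)cc1 | starting material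
8 | 4-(methoxymethoxy)benzaldehyde | COCOc1ccc(C=O)cc1 | intermediate
9 | methyl acetate | COC(C)=O | starting material
10 | methyl (±)-3-hydroxy-3-[4-(methoxymethoxy)phenyl]propanoate | COCOc1ccc(C(O)CC(=O)OC)cc1 | intermediate
11 | methyl (±)-3-[(tert-butyldimethylsilyl)oxy]-3-[4-(methoxymethoxy)phenyl]propanoate | COCOc1ccc(C(CC(=O)OC)O[Si](C)(C)C(C)(C)C)cc1 | intermediate
12 | (±)-3-[(tert-butyldimethylsilyl)oxy]-3-[4-(methoxymethoxy)phenyl]propanoic acid | COCOc1ccc(C(CC(=O)O)O[Si](C)(C)C(C)(C)C)cc1 | intermediate
13 | (±)-3-[(tert-butyldimethylsilyl)oxy]-3-[4-(methoxymethoxy)phenyl]propanoyl chloride | COCOc1ccc(C(CC(=O)Cl)O[Si](C)(C)C(C)(C)C)cc1 | intermediate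
14 | 8β-O-acyl derivative of 6 (acyl from 13; 8α-CHO; 1:1 at C13) | COC(=O)C1=CO[C@@H](OC)[C@H]2[C@@H]1C=C[C@]2(C=O)OC(=O)CC(O[Si](C)(C)C(C)(C)C)c1ccc(OCOC)cc1 | intermediate
15 | spiro β-hydroxy-γ-lactone (lactone O on C8 β, C10 α; mixture at C10/C11/C13) | COC(=O)C1=CO[C@@H](OC)[C@H]2[C@@H]1C=C[C@]23OC(=O)C(C(O[Si](C)(C)C(C)(C)C)c4ccc(OCOC)cc4)C3O | intermediate
16 | spiro-butenolide (C10=C11, α-CH(OTBS)Ar; 1:1 at C13) | COC(=O)C1=CO[C@@H](OC)[C@H]2[C@@H]1C=C[C@]23OC(=O)C(C(O[Si](C)(C)C(C)(C)C)c4ccc(OCOC)cc4)=C3 | intermediate
17 | prismatomerin | COC(=O)C1=CO[C@@H]2O[C@H]3/C(=C\c4ccc(O)cc4)C(=O)O[C@]34C=C[C@H]1[C@H]24 | intermediate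
18 | 3-O-acetylprismatomerin | COC(=O)C1=CO[C@@H]2O[C@H]3/C(=C\c4ccc(OC(C)=O)cc4)C(=O)O[C@]34C=C[C@H]1[C@H]24 | target

## Summary
- **Total steps:** 15.
- **Longest linear sequence:** 10 (steps 1–5 then 11–15; the other arm, steps 6–10 then 11–15, is also 10).

**Three steps most likely to fail, with fallbacks:**
1. **Step 14** (one-pot deprotection and SN2′ acetalisation; cation side reactions or E/Z mixtures). Fallback: form the C1–O–C10 bond before the C–C closure. Convert 6 to its cyclic C1–O–C10 methyl acetal, esterify C8–OH with a 2-(phenylselanyl)-3-arylpropanoic acid, close the lactone by intramolecular Mukaiyama aldol of the silyl ketene acetal onto the C10 oxocarbenium (cis fusion forced), then unveil the arylidene by selenoxide elimination.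
2. **Step 12** (strained 5-enolendo aldol; possible retro-aldol or β-silyloxy elimination). Fallback: make the C10–C11 bond intermolecularly. Add the lithium enolate of the tert-butyl ester analogue of 11 to the 8-O-TES ether of 6, then acid-mediated lactonisation onto C8–OH and dehydration to reach 16.
3. **Step 11** (acylating a hindered tertiary α-hydroxy aldehyde). Fallback: change the order. Mono-TES-protect the primary alcohol of diol 5, acylate the tertiary lithium alkoxide with 13, remove TES (HF·pyridine) and only then oxidise to aldehyde 14.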